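**Strategy.** Ring A (the acetoxycyclohexene bearing the alkyne) is treated as the enol triflate of a 2,2,6-trimethylcyclohexanone: C6 is a masked carbonyl between the gem-dimethyl carbon C1 and the methyl-bearing C5. This ketone arises by one-carbon ring expansion of (S)-4-silyloxy-2,2-dimethylcyclopentanone with diazoethane. The quaternary carbon is disfavoured in the migration, so CH(CH3) is inserted only on the CH2 side, and the carbinol stereocentre, set by catalytic conjugate borylation, is untouched. The derived triflate feeds both end rings: Sonogashira coupling for ring A, carbonylation and asymmetric epoxidation for ring B. A bromo-ylidenebutenolide then links the halves by Stille and Suzuki couplings.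

Key step: step 4

Remarks on the chemistry:
- Locants: ring A is the acetoxycyclohexene, with C1 (gem-dimethyl), C2, C3 (acetoxy), C4, C5 (methyl-bearing sp2 carbon) and C6 (alkyne-bearing sp2 carbon). The chain runs from C7 (alkyne carbon on ring A) to C18 (ylidene-bearing lactone carbon). Ring B is the epoxycyclohexane and ring C the butenolide.
- Diazoethane is treated as a reagent, used as a freshly prepared toluene solution (base cleavage of commercial N-ethyl-N-nitrosourea).
- In step 2 the ligand enantiomer is the one that gives the S boronate; its antipode would give the R series.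

Step 1
Reactants: 1 2,2-dimethylcyclopentanone
Product: 2 5,5-dimethylcyclopent-2-en-1-one
Conditions: IBX, DMSO/toluene (1:2), 70 °C
Reagents that add atoms: none
Why: IBX dehydrogenates ketones to enones through the enol, and since only one α-carbon of 1 carries hydrogen a single enone can form.

Step 2
Reactants: 2 5,5-dimethylcyclopent-2-en-1-one
Product: 4 (S)-4-hydroxy-2,2-dimethylcyclopentanone, via β-boryl ketone 3 (not isolated)
Conditions: B2pin2, CuCl (3 mol %), NaOtBu (5 mol %), chiral ferrocenyl bisphosphine of the Josiphos family, MeOH (2 equiv), THF, rt; then NaBO3·4H2O, THF/H2O, rt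
Reagents that add atoms: bis(pinacolato)diboron CC1(C)OB(OC1(C)C)B1OC(C)(C)C(C)(C)O1 (boron of 3); sodium perborate [Na+].[O-]OB=O (oxygen of 4)
Why: Copper-catalysed asymmetric conjugate borylation, in which the chiral bisphosphine–copper boryl adds to one face of the β-carbon (catalyst control sets the S centre), methanol protonates the copper enolate and perborate oxidises the C–B bond with retention.

Step 3
Reactants: 4 (S)-4-hydroxy-2,2-dimethylcyclopentanone
Product: 5 (S)-4-(tert-butyldimethylsilyloxy)-2,2-dimethylcyclopentanone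
Conditions: TBSCl, imidazole, DMF, 0 °C → rt
Reagents that add atoms: tert-butyldimethylsilyl chloride CC(C)(C)[Si](C)(C)Cl
Why: Silyl ether formation under near-neutral conditions, which avoids β-elimination of the aldol-type alcohol.

Step 4
Reactants: 5 (S)-4-(tert-butyldimethylsilyloxy)-2,2-dimethylcyclopentanone
Product: 6 (4R)-4-(tert-butyldimethylsilyloxy)-2,2,6-trimethylcyclohexanone (both C6 epimers)
Conditions: CH3CHN2 (1.5 equiv, toluene solution), Sc(OTf)3 (10 mol %), toluene, −78 → −40 °C
Reagents that add atoms: diazoethane CC=[N+]=[N-]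
Why: Diazoethane adds through carbon to the Sc(OTf)3-activated carbonyl of 5 to give a β-alkoxy diazonium betaine, and the ring C–C bond anti to the departing N2 shifts to the diazonium carbon, so the cyclopentanone becomes a cyclohexanone by a 1,2-migration and not by a cyclisation. The closest known reaction type is the Lewis-acid-catalysed homologation of cycloalkanones with non-stabilised diazoalkanes (a Tiffeneau–Demjanov-type carbon insertion). The step needs regioselectivity between the two α-carbons: the quaternary carbon shields its side of the carbonyl and, as is general for these insertions into α-substituted cycloalkanones, the less substituted CH2 carbon migrates, so CH(CH3) is inserted between the carbonyl and CH2; this puts the future C5 methyl next to the carbonyl that becomes C6 and leaves the gem-dimethyl carbon (future C1) on the other side. A second insertion is not expected because the carbonyl of 6 is flanked by a quaternary and a tertiary carbon. The new CH(CH3) stereocentre is not controlled and need not be, since it becomes sp2 in step 5; the silyloxy-bearing carbon is remote from the migrating bond and keeps its configuration (4R in 6 by the priority rules).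

Step 5
Reactants: 6 (4R)-4-(tert-butyldimethylsilyloxy)-2,2,6-trimethylcyclohexanone
Product: 8 (R)-4-(tert-butyldimethylsilyloxy)-2,6,6-trimethylcyclohex-1-en-1-yl trifluoromethanesulfonate, via lithium enolate 7 (not isolated)
Conditions: LiN(iPr)2, THF, −78 → 0 °C; PhNTf2, 0 °C → rt
Reagents that add atoms: N-phenylbis(trifluoromethanesulfonimide) O=S(=O)(N(c1ccccc1)S(=O)(=O)C(F)(F)F)C(F)(F)F
Why: Only the CH(CH3) side of 6 can enolise, so deprotonation and O-sulfonylation (enol triflate formation) give the tetrasubstituted triflate regiospecifically and erase the uncontrolled methyl-bearing centre.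

Step 6
Reactants: 8 (R)-4-(tert-butyldimethylsilyloxy)-2,6,6-trimethylcyclohex-1-en-1-yl trifluoromethanesulfonate
Product: 9 (R)-3,5,5-trimethyl-4-(trifluoromethylsulfonyloxy)cyclohex-3-en-1-yl acetate
Conditions: Ac2O, FeCl3 (10 mol %), CH2Cl2, 0 °C
Reagents that add atoms: acetic anhydride CC(=O)OC(C)=O
Why: Lewis-acid-catalysed acylative cleavage of the silyl ether (direct silyl-to-acetate exchange) breaks the Si–O and not the C–O bond, so the carbinol configuration is retained and the enol triflate is untouched.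

Step 7
Reactants: 9 (R)-3,5,5-trimethyl-4-(trifluoromethylsulfonyloxy)cyclohex-3-en-1-yl acetate; 10 (E)-3-methylpent-2-en-4-yn-1-ol
Product: 11 (R)-4-[(E)-5-hydroxy-3-methylpent-3-en-1-yn-1-yl]-3,5,5-trimethylcyclohex-3-en-1-yl acetate
Conditions: Pd(PPh3)4 (5 mol %), CuI (10 mol %), iPr2NH, DMF, rt → 40 °C
Reagents that add atoms: none
Why: Sonogashira coupling of an enol triflate with a terminal alkyne (oxidative addition to zerovalent palladium, copper acetylide transmetalation), which leaves the E alkene of 10 and the acetate unchanged.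

Step 8
Reactants: 11 (R)-4-[(E)-5-hydroxy-3-methylpent-3-en-1-yn-1-yl]-3,5,5-trimethylcyclohex-3-en-1-yl acetate
Product: 12 (R)-3,5,5-trimethyl-4-[(E)-3-methyl-5-oxopent-3-en-1-yn-1-yl]cyclohex-3-en-1-yl acetate
Conditions: MnO2, CH2Cl2, rt
Reagents that add atoms: none
Why: MnO2 oxidises only the allylic primary alcohol to the enal without isomerising the E double bond.

Step 9
Reactants: 12 (R)-3,5,5-trimethyl-4-[(E)-3-methyl-5-oxopent-3-en-1-yn-1-yl]cyclohex-3-en-1-yl acetate
Product: 13 (R)-4-[(3E,5E)-6-iodo-3-methylhexa-3,5-dien-1-yn-1-yl]-3,5,5-trimethylcyclohex-3-en-1-yl acetate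
Conditions: CrCl2, CHI3, THF, 0 °C → rt, dark
Reagents that add atoms: iodoform IC(I)I
Why: Takai olefination, in which the geminal dichromium species from CHI3 and CrCl2 adds to the aldehyde and eliminates to the E vinyl iodide (C12).

Step 10
Reactants: 8 (R)-4-(tert-butyldimethylsilyloxy)-2,6,6-trimethylcyclohex-1-en-1-yl trifluoromethanesulfonate
Product: 14 methyl (R)-4-(tert-butyldimethylsilyloxy)-2,6,6-trimethylcyclohex-1-ene-1-carboxylate
Conditions: CO (1 atm), MeOH, Pd(OAc)2 (5 mol %), PPh3 (10 mol %), Et3N, DMF, 65 °C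
Reagents that add atoms: carbon monoxide [C-]#[O+]; methanol CO
Why: Palladium-catalysed alkoxycarbonylation of the enol triflate (oxidative addition, CO insertion, methanolysis of the acyl palladium) installs the exocyclic carbon of ring B.

Step 11
Reactants: 14 methyl (R)-4-(tert-butyldimethylsilyloxy)-2,6,6-trimethylcyclohex-1-ene-1-carboxylate
Product: 15 [(R)-4-(tert-butyldimethylsilyloxy)-2,6,6-trimethylcyclohex-1-en-1-yl]methanol
Conditions: iBu2AlH, CH2Cl2, −78 °C
Reagents that add atoms: none
Why: iBu2AlH reduces the hindered conjugated ester to the allylic alcohol at low temperature, with the silyl ether inert.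

Step 12
Reactants: 15 [(R)-4-(tert-butyldimethylsilyloxy)-2,6,6-trimethylcyclohex-1-en-1-yl]methanol
Product: 16 [4-(tert-butyldimethylsilyloxy)-2,2,6-trimethyl-7-oxabicyclo[4.1.0]heptan-1-yl]methanol, oxirane oxygen trans to the silyloxy group, carbinol carbon as in 8
Conditions: Ti(OiPr)4 (0.2 equiv), D-(−)-diethyl tartrate (0.25 equiv), tBuOOH, 4 Å MS, CH2Cl2, −20 °C
Reagents that add atoms: tert-butyl hydroperoxide CC(C)(C)OO
Why: Sharpless asymmetric epoxidation, in which the D-(−)-tartrate–titanium peroxide delivers oxygen to the alkene face opposite to the silyloxy group (reagent control), setting both oxirane stereocentres of ring B.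

Step 13
Reactants: 16 the trans epoxy alcohol
Product: 17 4-(tert-butyldimethylsilyloxy)-2,2,6-trimethyl-7-oxabicyclo[4.1.0]heptane-1-carbaldehyde, configuration as in 16
Conditions: Dess–Martin periodinane, NaHCO3, CH2Cl2, 0 °C → rt
Reagents that add atoms: none
Why: Buffered Dess–Martin oxidation of the primary alcohol gives the non-enolisable epoxy aldehyde without touching the oxirane.

Step 14
Reactants: 17 the epoxy aldehyde
Product: 18 tert-butyl[(1-ethynyl-2,2,6-trimethyl-7-oxabicyclo[4.1.0]heptan-4-yl)oxy]dimethylsilane, configuration as in 16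
Conditions: dimethyl (1-diazo-2-oxopropyl)phosphonate, K2CO3, MeOH, 0 °C → rt
Reagents that add atoms: dimethyl (1-diazo-2-oxopropyl)phosphonate COP(=O)(OC)C(=[N+]=[N-])C(C)=O
Why: Seyferth–Gilbert homologation with the Ohira–Bestmann reagent (addition of the diazomethylphosphonate anion, loss of phosphate and N2, 1,2-hydrogen shift of the alkylidene carbene) suits this aldehyde, which has no α-hydrogen.

Step 15
Reactants: 18 the silyl-protected epoxy alkyne
Product: 19 1-ethynyl-2,2,6-trimethyl-7-oxabicyclo[4.1.0]heptan-4-ol, configuration as in ring B of the target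
Conditions: Bu4NF, THF, 0 °C → rt
Reagents that add atoms: none
Why: Fluoride cleaves the silyl ether at a stage where only an alkyne, an oxirane and the alcohol are present.

Step 16
Reactants: 19 the hydroxy epoxy alkyne
Product: 20 1-[(E)-2-(tributylstannyl)vinyl]-2,2,6-trimethyl-7-oxabicyclo[4.1.0]heptan-4-ol, configuration as in ring B of the target
Conditions: Bu3SnH, PdCl2(PPh3)2 (2 mol %), THF, 0 °C
Reagents that add atoms: tributyltin hydride CCCC[SnH](CCCC)CCCC
Why: Palladium-catalysed hydrostannation is a syn addition that places tin on the terminal carbon because the other alkyne carbon bears a quaternary centre, giving the E vinylstannane.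

Step 17
Reactants: 10 (E)-3-methylpent-2-en-4-yn-1-ol
Product: 21 (E)-3-methylpent-2-en-4-ynal
Conditions: MnO2, CH2Cl2, rt (solution used without concentration)
Reagents that add atoms: none
Why: MnO2 oxidation of the allylic alcohol gives the enynal with retention of the E geometry.

Step 18
Reactants: 21 (E)-3-methylpent-2-en-4-ynal
Product: 22 2-[(1E,3E)-4-methylhexa-1,3-dien-5-yn-1-yl]-4,4,5,5-tetramethyl-1,3,2-dioxaborolane
Conditions: CrCl2, Cl2CHBpin, LiI, THF, rt
Reagents that add atoms: 2-(dichloromethyl)-4,4,5,5-tetramethyl-1,3,2-dioxaborolane ClC(Cl)B1OC(C)(C)C(C)(C)O1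
Why: Takai–Utimoto boron variant of the chromium olefination, in which the geminal dichromium boronate adds to the aldehyde and eliminates to the E alkenyl pinacol boronate (C13), the terminal alkyne being inert.

Step 19
Reactants: 23 propiolic acid
Product: 24 (E)-2,3-dibromoacrylic acid
Conditions: Br2 (1.0 equiv), CHCl3, 0 °C → rt, dark
Reagents that add atoms: bromine BrBr
Why: Ionic anti addition of bromine across the alkyne gives the E dibromide, which places the β-bromine cis to the carboxyl group as the later lactonisation requires.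

Step 20
Reactants: 24 (E)-2,3-dibromoacrylic acid; 22 the dienyne pinacol boronate
Product: 26 (Z)-3-bromo-5-[(2E,4E)-2-methyl-5-(4,4,5,5-tetramethyl-1,3,2-dioxaborolan-2-yl)penta-2,4-dien-1-ylidene]furan-2(5H)-one, via enynoic acid 25 (not isolated)
Conditions: PdCl2(PPh3)2 (5 mol %), CuI (10 mol %), Et3N, MeCN, rt
Reagents that add atoms: none
Why: Tandem Sonogashira coupling/lactonisation, in which the β-C–Br bond reacts before the α-C–Br bond with retention and the cis carboxylate then adds 5-exo-dig anti across the metal-activated alkyne to give the Z ylidenebutenolide (ring C), the boronate being inert without aqueous base.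

Step 21
Reactants: 26 the bromo-ylidenebutenolide boronate; 20 the ring-B vinylstannane
Product: 27 (Z)-3-[(E)-2-(4-hydroxy-2,2,6-trimethyl-7-oxabicyclo[4.1.0]heptan-1-yl)vinyl]-5-[(2E,4E)-2-methyl-5-(4,4,5,5-tetramethyl-1,3,2-dioxaborolan-2-yl)penta-2,4-dien-1-ylidene]furan-2(5H)-one, ring B configured as in 20
Conditions: Pd2(dba)3 (5 mol %), AsPh3 (20 mol %), NMP, 50 °C, dark
Reagents that add atoms: none
Why: Stille coupling at the lactone C–Br bond with retention of the E geometry of the stannane, the pinacol boronate not transmetalating under base-free conditions.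

Step 22
Reactants: 13 the ring-A dienyne iodide; 27 the ring-B/ring-C trienyl boronate
Product: 28 pyrrhoxanthin (the target)
Conditions: Pd(OAc)2 (5 mol %), SPhos (10 mol %), K3PO4 (3 M aq.), THF, rt, dark, argon
Reagents that add atoms: none
Why: Suzuki–Miyaura coupling of an alkenyl iodide with an alkenyl boronate forms the C12–C13 single bond with retention at both alkenes under mild aqueous phosphate at room temperature, which the acetate, lactone and oxirane should tolerate.

**Compound list**

1 | 2,2-dimethylcyclopentanone | CC1(C)CCCC1=O | starting material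
2 | 5,5-dimethylcyclopent-2-en-1-one | CC1(C)CC=CC1=O | intermediate
3 | (S)-2,2-dimethyl-4-(4,4,5,5-tetramethyl-1,3,2-dioxaborolan-2-yl)cyclopentanone | O=C1C[C@@H](B2OC(C)(C)C(C)(C)O2)CC1(C)C | intermediate
4 | (S)-4-hydroxy-2,2-dimethylcyclopentanone | O=C1C[C@@H](O)CC1(C)C | intermediate
5 | (S)-4-(tert-butyldimethylsilyloxy)-2,2-dimethylcyclopentanone | O=C1C[C@@H](O[Si](C)(C)C(C)(C)C)CC1(C)C | intermediate
6 | (4R)-4-(tert-butyldimethylsilyloxy)-2,2,6-trimethylcyclohexanone (C6 epimers) | O=C1C(C)C[C@@H](O[Si](C)(C)C(C)(C)C)CC1(C)C | intermediate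
7 | lithium (R)-4-(tert-butyldimethylsilyloxy)-2,6,6-trimethylcyclohex-1-en-1-olate | [Li+].[O-]C1=C(C)C[C@@H](O[Si](C)(C)C(C)(C)C)CC1(C)C | intermediate
8 | (R)-4-(tert-butyldimethylsilyloxy)-2,6,6-trimethylcyclohex-1-en-1-yl trifluoromethanesulfonate | O=S(=O)(OC1=C(C)C[C@@H](O[Si](C)(C)C(C)(C)C)CC1(C)C)C(F)(F)F | intermediate
9 | (R)-3,5,5-trimethyl-4-(trifluoromethylsulfonyloxy)cyclohex-3-en-1-yl acetate | CC(=O)O[C@@H]1CC(C)=C(OS(=O)(=O)C(F)(F)F)C(C)(C)C1 | intermediate
10 | (E)-3-methylpent-2-en-4-yn-1-ol | C#C/C(C)=C/CO | starting material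
11 | (R)-4-[(E)-5-hydroxy-3-methylpent-3-en-1-yn-1-yl]-3,5,5-trimethylcyclohex-3-en-1-yl acetate | CC(=O)O[C@@H]1CC(C)=C(C#C/C(C)=C/CO)C(C)(C)C1 | intermediate
12 | (R)-3,5,5-trimethyl-4-[(E)-3-methyl-5-oxopent-3-en-1-yn-1-yl]cyclohex-3-en-1-yl acetate | CC(=O)O[C@@H]1CC(C)=C(C#C/C(C)=C/C=O)C(C)(C)C1 | intermediate
13 | (R)-4-[(3E,5E)-6-iodo-3-methylhexa-3,5-dien-1-yn-1-yl]-3,5,5-trimethylcyclohex-3-en-1-yl acetate | CC(=O)O[C@@H]1CC(C)=C(C#C/C(C)=C/C=C/I)C(C)(C)C1 | intermediate
14 | methyl (R)-4-(tert-butyldimethylsilyloxy)-2,6,6-trimethylcyclohex-1-ene-1-carboxylate | COC(=O)C1=C(C)C[C@@H](O[Si](C)(C)C(C)(C)C)CC1(C)C | intermediate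
15 | [(R)-4-(tert-butyldimethylsilyloxy)-2,6,6-trimethylcyclohex-1-en-1-yl]methanol | OCC1=C(C)C[C@@H](O[Si](C)(C)C(C)(C)C)CC1(C)C | intermediate
16 | [4-(tert-butyldimethylsilyloxy)-2,2,6-trimethyl-7-oxabicyclo[4.1.0]heptan-1-yl]methanol, oxirane trans to the silyloxy group | OC[C@@]12O[C@]1(C)C[C@@H](O[Si](C)(C)C(C)(C)C)CC2(C)C | intermediate
17 | 4-(tert-butyldimethylsilyloxy)-2,2,6-trimethyl-7-oxabicyclo[4.1.0]heptane-1-carbaldehyde, configuration as in 16 | O=C[C@@]12O[C@]1(C)C[C@@H](O[Si](C)(C)C(C)(C)C)CC2(C)C | intermediate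
18 | tert-butyl[(1-ethynyl-2,2,6-trimethyl-7-oxabicyclo[4.1.0]heptan-4-yl)oxy]dimethylsilane, configuration as in 16 | C#C[C@@]12O[C@]1(C)C[C@@H](O[Si](C)(C)C(C)(C)C)CC2(C)C | intermediate
19 | 1-ethynyl-2,2,6-trimethyl-7-oxabicyclo[4.1.0]heptan-4-ol, configuration as in ring B of the target | C#C[C@@]12O[C@]1(C)C[C@@H](O)CC2(C)C | intermediate
20 | 1-[(E)-2-(tributylstannyl)vinyl]-2,2,6-trimethyl-7-oxabicyclo[4.1.0]heptan-4-ol, configuration as in ring B of the target | CCCC[Sn](CCCC)(CCCC)/C=C/[C@@]12O[C@]1(C)C[C@@H](O)CC2(C)C | intermediate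
21 | (E)-3-methylpent-2-en-4-ynal | C#C/C(C)=C/C=O | intermediate
22 | 2-[(1E,3E)-4-methylhexa-1,3-dien-5-yn-1-yl]-4,4,5,5-tetramethyl-1,3,2-dioxaborolane | C#C/C(C)=C/C=C/B1OC(C)(C)C(C)(C)O1 | intermediate
23 | propiolic acid | C#CC(=O)O | starting material
24 | (E)-2,3-dibromoacrylic acid | Br/C=C(/Br)C(=O)O | intermediate
25 | (2E,6E,8E)-2-bromo-6-methyl-9-(4,4,5,5-tetramethyl-1,3,2-dioxaborolan-2-yl)nona-2,6,8-trien-4-ynoic acid | CC1(C)OB(/C=C/C=C(C)/C#C/C=C(/Br)C(=O)O)OC1(C)C | intermediate
26 | (Z)-3-bromo-5-[(2E,4E)-2-methyl-5-(4,4,5,5-tetramethyl-1,3,2-dioxaborolan-2-yl)penta-2,4-dien-1-ylidene]furan-2(5H)-one | CC1(C)OB(/C=C/C=C(C)/C=C2C=C(Br)C(=O)O/2)OC1(C)C | intermediate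
27 | (Z)-3-[(E)-2-(4-hydroxy-2,2,6-trimethyl-7-oxabicyclo[4.1.0]heptan-1-yl)vinyl]-5-[(2E,4E)-2-methyl-5-(4,4,5,5-tetramethyl-1,3,2-dioxaborolan-2-yl)penta-2,4-dien-1-ylidene]furan-2(5H)-one, ring B as in 20 | CC1(C)OB(/C=C/C=C(C)/C=C2C=C(/C=C/[C@@]34O[C@]3(C)C[C@@H](O)CC4(C)C)C(=O)O/2)OC1(C)C | intermediate
28 | pyrrhoxanthin | CC(=O)O[C@@H]1CC(C)=C(C#C/C(C)=C/C=C/C=C/C=C(C)/C=C2C=C(/C=C/[C@@]34O[C@]3(C)C[C@@H](O)CC4(C)C)C(=O)O/2)C(C)(C)C1 | target

**Step count.** Total: 22 steps. Longest linear sequence: 14 steps (steps 1–5, 10–16, 21, 22).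

**Steps most likely to fail**

Step 4. The hindered carbonyl may add diazoethane sluggishly, or the quaternary carbon may migrate competitively and give the regioisomeric ketone. The fallback keeps the ring enlargement but drives it by cyclopropane strain release; it sets out from 5 and comes back at 6. Enolisation of 5 on its only enolisable side (LiN(iPr)2, Me3SiCl, THF, −78 °C) should give the trimethylsilyl enol ether F1. Cyclopropanation (Et2Zn, CH2I2, CH2Cl2, 0 °C) should give the siloxybicyclo[3.1.0]hexane F2. FeCl3 in DMF should open the internal cyclopropane bond oxidatively, and NaOAc in MeOH should then eliminate HCl to give the ring-enlarged enone F3. Conjugate reduction with LiBH(sBu)3 (THF, −78 °C) and trapping of the regiodefined enolate with MeI should give 6.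

Step 16. Zerovalent palladium may ionise the propargylic oxirane, or tin may be delivered to the internal carbon. The fallback replaces alkyne hydrometalation by a chromium-mediated stannyl olefination; it sets out from 17 and comes back at 20. Treatment of 17 with Bu3SnCHBr2, CrCl2 and LiI (THF/DMF, rt) should give the silyl-protected E vinylstannane F4, and Bu4NF in THF should then give 20.

Step 22. Aqueous base may cleave the acetate or open the lactone on the fully assembled chromophore, and the trienyl boronate may protodeboronate or isomerise. The fallback makes the same C12–C13 bond by a base-free Stille coupling; it sets out from 12 and 24 (with 10 and 20) and comes back at 28.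
- Aldehyde 12 with Bu3SnCHBr2, CrCl2 and LiI should give the ring-A dienyne stannane F5.
- Acid 24 and enynol 10 under the conditions of step 20 should give the bromo-ylidenebutenolide alcohol F6.
- Stille coupling of F6 with 20 (as in step 21) should give the ring-B/ring-C allylic alcohol F7.
- MnO2 should oxidise F7 to the aldehyde F8.
- CHI3 and CrCl2 should convert F8 into the E trienyl iodide F9.
- F5 and F9 with Pd2(dba)3 and AsPh3 in NMP at rt should give 28.

**Further compounds**

F1 | step 4 | (S)-tert-butyl{[4,4-dimethyl-3-(trimethylsilyloxy)cyclopent-2-en-1-yl]oxy}dimethylsilane | C[Si](C)(C)OC1=C[C@@H](O[Si](C)(C)C(C)(C)C)CC1(C)C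
F2 | step 4 | 4-(tert-butyldimethylsilyloxy)-2,2-dimethyl-1-(trimethylsilyloxy)bicyclo[3.1.0]hexane (cyclopropane diastereomers) | C[Si](C)(C)OC12CC1[C@@H](O[Si](C)(C)C(C)(C)C)CC2(C)C
F3 | step 4 | (S)-4-(tert-butyldimethylsilyloxy)-6,6-dimethylcyclohex-2-en-1-one | O=C1C=C[C@@H](O[Si](C)(C)C(C)(C)C)CC1(C)C
F4 | step 16 | tert-butyldimethyl({1-[(E)-2-(tributylstannyl)vinyl]-2,2,6-trimethyl-7-oxabicyclo[4.1.0]heptan-4-yl}oxy)silane, configuration as in 16 | CCCC[Sn](CCCC)(CCCC)/C=C/[C@@]12O[C@]1(C)C[C@@H](O[Si](C)(C)C(C)(C)C)CC2(C)C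
F5 | step 22 | (R)-3,5,5-trimethyl-4-[(3E,5E)-3-methyl-6-(tributylstannyl)hexa-3,5-dien-1-yn-1-yl]cyclohex-3-en-1-yl acetate | CC(=O)O[C@@H]1CC(C)=C(C#C/C(C)=C/C=C/[Sn](CCCC)(CCCC)CCCC)C(C)(C)C1
F6 | step 22 | (Z)-3-bromo-5-[(E)-4-hydroxy-2-methylbut-2-en-1-ylidene]furan-2(5H)-one | OC/C=C(C)/C=C1C=C(Br)C(=O)O/1
F7 | step 22 | (Z)-3-[(E)-2-(4-hydroxy-2,2,6-trimethyl-7-oxabicyclo[4.1.0]heptan-1-yl)vinyl]-5-[(E)-4-hydroxy-2-methylbut-2-en-1-ylidene]furan-2(5H)-one, ring B as in 20 | OC/C=C(C)/C=C1C=C(/C=C/[C@@]23O[C@]2(C)C[C@@H](O)CC3(C)C)C(=O)O/1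
F8 | step 22 | (E)-4-{(Z)-4-[(E)-2-(4-hydroxy-2,2,6-trimethyl-7-oxabicyclo[4.1.0]heptan-1-yl)vinyl]-5-oxofuran-2(5H)-ylidene}-3-methylbut-2-enal, ring B as in 20 | O=C/C=C(C)/C=C1C=C(/C=C/[C@@]23O[C@]2(C)C[C@@H](O)CC3(C)C)C(=O)O/1
F9 | step 22 | (Z)-3-[(E)-2-(4-hydroxy-2,2,6-trimethyl-7-oxabicyclo[4.1.0]heptan-1-yl)vinyl]-5-[(2E,4E)-5-iodo-2-methylpenta-2,4-dien-1-ylidene]furan-2(5H)-one, ring B as in 20 | I/C=C/C=C(C)/C=C1C=C(/C=C/[C@@]23O[C@]2(C)C[C@@H](O)CC3(C)C)C(=O)O/1
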